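The furanone ring is treated as the cyclic vinyl ester of a 2-methyl-3-oxo acid: O1–C5 is a carboxylate–vinyl bond and C3–C4 a Claisen bond. Everything rests on a [3+2] union of the propanoic acid dianion (O1, C2, C3) with an (E)-2-bromo-2-enoyl chloride (C4, C5) that already carries the whole furanoterpenoid chain. In one operation C-acylation makes C3–C4 and copper-catalysed intramolecular O-vinylation closes O1–C5 with retention, so the E geometry of the exocyclic C5=C6 bond is inherited from the vinyl bromide. The chain comes from farnesyl acetate; a ruthenium-catalysed asymmetric hydrogenation sets the single stereocentre.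

Key step: step 12

Remark on the chemistry: the exocyclic alkene is read from the structure as 5E (ring oxygen O1 and the side chain on opposite sides, the chain cis to C4) and the allylic stereocentre as S; the route is built for this isomer. Locants used: O1 ring oxygen, C2 lactone carbonyl, C3 methyl-bearing carbon, C4 carbon bearing the acyloxy group, C5 ring carbon of the exocyclic alkene, C6 its outer carbon.

Step 1
Reactants: 1 (2E,6E)-3,7,11-trimethyldodeca-2,6,10-trien-1-yl acetate (farnesyl acetate)
Product: 2 (2E,6E,10E)-12-hydroxy-3,7,11-trimethyldodeca-2,6,10-trien-1-yl acetate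
Conditions: SeO2 (0.3 equiv), t-BuOOH (3 equiv), salicylic acid (0.1 equiv), CH2Cl2, 0 °C → rt
Reagents that add atoms: tert-butyl hydroperoxide CC(C)(C)OO (oxygen relayed through SeO2)
Why: Catalytic SeO2 allylic oxidation (ene reaction, then [2,3]-sigmatropic shift) should attack the most electron-rich terminal trisubstituted alkene at its E-methyl group, giving the 10E allylic alcohol, while the acetate deactivates the 2,3-alkene.

Step 2
Reactants: 2 (2E,6E,10E)-12-hydroxy-3,7,11-trimethyldodeca-2,6,10-trien-1-yl acetate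
Product: 3 (2E,6E,10E)-3,7,11-trimethyl-12-oxododeca-2,6,10-trien-1-yl acetate
Conditions: MnO2 (activated, excess), CH2Cl2, rt
Reagents that add atoms: none
Why: MnO2 oxidises only the allylic alcohol to the enal and leaves alkene geometry and the acetate untouched.

Step 3
Reactants: 3 (2E,6E,10E)-3,7,11-trimethyl-12-oxododeca-2,6,10-trien-1-yl acetate
Product: 4 (2E,6E,10E)-12-acetoxy-2,6,10-trimethyldodeca-2,6,10-trienoic acid
Conditions: NaClO2, NaH2PO4, 2-methylbut-2-ene (20 equiv), t-BuOH/H2O, 0 °C
Reagents that add atoms: sodium chlorite [Na+].[O-]Cl=O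
Why: Pinnick oxidation converts the enal into the acid, the excess 2-methylbut-2-ene traps HOCl so the trisubstituted alkenes survive, and the step is placed before the oxidation-sensitive furan is introduced.

Step 4
Reactants: 4 (2E,6E,10E)-12-acetoxy-2,6,10-trimethyldodeca-2,6,10-trienoic acid
Product: 5 (2S,6E,10E)-12-acetoxy-2,6,10-trimethyldodeca-6,10-dienoic acid
Conditions: Ru(OAc)2[(S)-H8-BINAP] (0.5 mol%), H2 (2 atm), MeOH, 20 °C
Reagents that add atoms: none
Why: Carboxylate-directed asymmetric hydrogenation of a tiglic-acid-type (E)-2-methyl-2-enoic acid with a ruthenium dicarboxylate–BINAP-type catalyst reduces only the conjugated alkene, and the (S)-ligand is chosen by analogy with tiglic acid giving (S)-2-methylbutanoic acid, so the 2S centre should be set by the ligand.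

Step 5
Reactants: 6 furan-3-ylmethanol
Product: 7 3-(chloromethyl)furan
Conditions: SOCl2, pyridine, Et2O, 0 °C
Reagents that add atoms: thionyl chloride O=S(Cl)Cl
Why: Chlorination of the primary alcohol through its chlorosulfite, with pyridine keeping the furan away from free HCl.

Step 6
Reactants: 5 (2S,6E,10E)-12-acetoxy-2,6,10-trimethyldodeca-6,10-dienoic acid; 7 3-(chloromethyl)furan
Product: 9 (2S,6E,10E)-13-(furan-3-yl)-2,6,10-trimethyltrideca-6,10-dienoic acid, via Grignard reagent 8 (not isolated)
Conditions: 7, Mg, THF, 0 °C (8, 3.2 equiv); added slowly to 5, Li2CuCl4 (5 mol%), THF, −20 → 0 °C; aq. NH4Cl, then dilute HCl to pH 3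
Reagents that add atoms: none
Why: Copper-catalysed allylic substitution of the primary allylic acetate by the Grignard reagent should proceed at the alpha carbon with retention of the E alkene, the first equivalent of 8 converting the acid into an inert magnesium carboxylate that is not enolised, so the stereocentre is kept.

Step 7
Reactants: 9 (2S,6E,10E)-13-(furan-3-yl)-2,6,10-trimethyltrideca-6,10-dienoic acid
Product: 10 (2S,6E,10E)-13-(furan-3-yl)-2,6,10-trimethyltrideca-6,10-dien-1-ol
Conditions: LiAlH4, THF, 0 °C → rt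
Reagents that add atoms: none
Why: Hydride reduction of the carboxylic acid to the primary alcohol, with isolated alkenes and the furan inert and the alpha centre untouched.

Step 8
Reactants: 10 (2S,6E,10E)-13-(furan-3-yl)-2,6,10-trimethyltrideca-6,10-dien-1-ol
Product: 11 (2S,6E,10E)-13-(furan-3-yl)-2,6,10-trimethyltrideca-6,10-dienal
Conditions: Dess–Martin periodinane, CH2Cl2, 0 °C → rt; used at once
Reagents that add atoms: none
Why: Dess–Martin oxidation gives the alpha-branched aldehyde under non-basic conditions that should not epimerise it.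

Step 9
Reactants: 12 methyl bis(2,2,2-trifluoroethyl)phosphonoacetate
Product: 13 methyl 2-[bis(2,2,2-trifluoroethoxy)phosphoryl]-2-bromoacetate
Conditions: NaH, THF, 0 °C; inverse addition to Br2 (1.05 equiv), THF, −78 °C
Reagents that add atoms: bromine BrBr
Why: Electrophilic alpha-bromination of the sodium phosphonoacetate enolate, with inverse addition keeping enolate away from the more acidic product to hold back dibromination.

Step 10
Reactants: 11 (2S,6E,10E)-13-(furan-3-yl)-2,6,10-trimethyltrideca-6,10-dienal; 13 methyl 2-[bis(2,2,2-trifluoroethoxy)phosphoryl]-2-bromoacetate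
Product: 14 methyl (2E,4S,8E,12E)-2-bromo-15-(furan-3-yl)-4,8,12-trimethylpentadeca-2,8,12-trienoate
Conditions: 13, t-BuOK, 18-crown-6, THF, −78 °C; then 11, −78 °C
Reagents that add atoms: none
Why: Horner–Wadsworth–Emmons olefination under Still–Gennari-type kinetic control (trifluoroethyl phosphonate, dissociated potassium base) should place the ester cis to the chain, which for the bromo compound is the 2E isomer with bromine trans to the chain, and the low temperature protects the aldehyde alpha centre.

Step 11
Reactants: 14 methyl (2E,4S,8E,12E)-2-bromo-15-(furan-3-yl)-4,8,12-trimethylpentadeca-2,8,12-trienoate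
Product: 15 (2E,4S,8E,12E)-2-bromo-15-(furan-3-yl)-4,8,12-trimethylpentadeca-2,8,12-trienoic acid
Conditions: LiOH·H2O, THF/H2O, 0 °C → rt; cold 1 M HCl to pH 3
Reagents that add atoms: lithium hydroxide [Li+].[OH-]
Why: Ester saponification; in the 2E isomer H and Br are cis, so anti-dehydrobromination to the alkynoate is not available, and hydroxide is too weak to remove the gamma C–H.

Step 12
Reactants: 15 (2E,4S,8E,12E)-2-bromo-15-(furan-3-yl)-4,8,12-trimethylpentadeca-2,8,12-trienoic acid; 16 propanoic acid
Product: 20 (5E)-5-[(2S,6E,10E)-13-(furan-3-yl)-2,6,10-trimethyltrideca-6,10-dien-1-ylidene]-4-hydroxy-3-methylfuran-2(5H)-one, via acid chloride 17 (not isolated), via dilithium propanoate dianion 18 (not isolated), via bromo keto acid dianion 19 (not isolated)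
Conditions: (a) 15, 1-chloro-N,N,2-trimethylprop-1-en-1-amine, CH2Cl2, 0 °C → rt, evaporate; (b) 16 (2.2 equiv), LiN(i-Pr)2 (4.4 equiv), THF, 0 °C, then 17 added at −78 °C; (c) CuI (20 mol%), trans-N,N'-dimethylcyclohexane-1,2-diamine (40 mol%), DMF, −78 → 60 °C; cold aq. citric acid
Reagents that add atoms: none
Why: Acid chloride 17, made under neutral conditions, C-acylates the dilithium dianion 18 at −78 °C (Claisen-type acylation of a carboxylic acid dianion, 1,2-attack) to form C3–C4, and the second equivalent of 18 deprotonates the product so that 19 is held as its enolate dianion, which does not decarboxylate and offers no electrophilic enone for 6-endo oxa-Michael closure to a 4-hydroxypyran-2-one. CuI and the diamine then effect an Ullmann-type intramolecular O-vinylation in which the copper carboxylate inserts into the vinyl C–Br bond and C–O reductive elimination forms O1–C5; the closest known reaction is the cyclisation of bromoalkenoic acids to enol lactones with monovalent copper. The furanone ring closes in the 5-exo mode at the vinyl carbon C5, the C5=C6 bond staying outside the ring, while closure through the enolate oxygen or C3 would need a three-membered ring. No stereocentre is created, and because oxidative addition and reductive elimination at a vinyl carbon retain configuration, O1 takes the place of the bromine trans to the chain and the exocyclic alkene should emerge E with the chain cis to C4. The selectivities needed are C- over O-acylation (hard dilithium dianion, inverse addition), five-ring O-vinylation over pyranone formation (enolate dianion plus copper catalysis) and preservation of the vinyl geometry and of the allylic stereocentre (no free enone during the heating, which is kept short and moderate).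

Step 13
Reactants: 20 (5E)-5-[(2S,6E,10E)-13-(furan-3-yl)-2,6,10-trimethyltrideca-6,10-dien-1-ylidene]-4-hydroxy-3-methylfuran-2(5H)-one; 21 octadecanoyl chloride
Product: 22 (5E)-5-[(2S,6E,10E)-13-(furan-3-yl)-2,6,10-trimethyltrideca-6,10-dien-1-ylidene]-3-methyl-2-oxo-2,5-dihydrofuran-4-yl octadecanoate
Conditions: 21 (1.1 equiv), pyridine (2 equiv), CH2Cl2, −20 → 0 °C, dark
Reagents that add atoms: none
Why: O-acylation of the acidic tetronic acid enol at O4 by the acid chloride with a weak base; C3 is blocked by its methyl group, and pyridine is too weak to remove the allylic C–H, so the stereocentre and the E alkene should be kept.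

Compound list
1 | (2E,6E)-3,7,11-trimethyldodeca-2,6,10-trien-1-yl acetate | CC(C)=CCC/C(C)=C/CC/C(C)=C/COC(C)=O | starting material
2 | (2E,6E,10E)-12-hydroxy-3,7,11-trimethyldodeca-2,6,10-trien-1-yl acetate | OC/C(C)=C/CC/C(C)=C/CC/C(C)=C/COC(C)=O | intermediate
3 | (2E,6E,10E)-3,7,11-trimethyl-12-oxododeca-2,6,10-trien-1-yl acetate | O=C/C(C)=C/CC/C(C)=C/CC/C(C)=C/COC(C)=O | intermediate
4 | (2E,6E,10E)-12-acetoxy-2,6,10-trimethyldodeca-2,6,10-trienoic acid | OC(=O)/C(C)=C/CC/C(C)=C/CC/C(C)=C/COC(C)=O | intermediate
5 | (2S,6E,10E)-12-acetoxy-2,6,10-trimethyldodeca-6,10-dienoic acid | OC(=O)[C@@H](C)CCC/C(C)=C/CC/C(C)=C/COC(C)=O | intermediate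
6 | furan-3-ylmethanol | OCc1ccoc1 | starting material
7 | 3-(chloromethyl)furan | ClCc1ccoc1 | intermediate
8 | (furan-3-ylmethyl)magnesium chloride | Cl[Mg]Cc1ccoc1 | intermediate
9 | (2S,6E,10E)-13-(furan-3-yl)-2,6,10-trimethyltrideca-6,10-dienoic acid | OC(=O)[C@@H](C)CCC/C(C)=C/CC/C(C)=C/CCc1ccoc1 | intermediate
10 | (2S,6E,10E)-13-(furan-3-yl)-2,6,10-trimethyltrideca-6,10-dien-1-ol | OC[C@@H](C)CCC/C(C)=C/CC/C(C)=C/CCc1ccoc1 | intermediate
11 | (2S,6E,10E)-13-(furan-3-yl)-2,6,10-trimethyltrideca-6,10-dienal | O=C[C@@H](C)CCC/C(C)=C/CC/C(C)=C/CCc1ccoc1 | intermediate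
12 | methyl bis(2,2,2-trifluoroethyl)phosphonoacetate | COC(=O)CP(=O)(OCC(F)(F)F)OCC(F)(F)F | starting material
13 | methyl 2-[bis(2,2,2-trifluoroethoxy)phosphoryl]-2-bromoacetate | COC(=O)C(Br)P(=O)(OCC(F)(F)F)OCC(F)(F)F | intermediate
14 | methyl (2E,4S,8E,12E)-2-bromo-15-(furan-3-yl)-4,8,12-trimethylpentadeca-2,8,12-trienoate | COC(=O)C(\Br)=C/[C@@H](C)CCC/C(C)=C/CC/C(C)=C/CCc1ccoc1 | intermediate
15 | (2E,4S,8E,12E)-2-bromo-15-(furan-3-yl)-4,8,12-trimethylpentadeca-2,8,12-trienoic acid | OC(=O)C(\Br)=C/[C@@H](C)CCC/C(C)=C/CC/C(C)=C/CCc1ccoc1 | intermediate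
16 | propanoic acid | CCC(=O)O | starting material
17 | (2E,4S,8E,12E)-2-bromo-15-(furan-3-yl)-4,8,12-trimethylpentadeca-2,8,12-trienoyl chloride | ClC(=O)C(\Br)=C/[C@@H](C)CCC/C(C)=C/CC/C(C)=C/CCc1ccoc1 | intermediate
18 | dilithium salt of the propanoic acid dianion | CC([Li])C(=O)O[Li] | intermediate
19 | (4E,6S,10E,14E)-4-bromo-17-(furan-3-yl)-2,6,10,14-tetramethyl-3-oxoheptadeca-4,10,14-trienoic acid, present as its dilithium enolate carboxylate | CC(C(=O)O)C(=O)C(\Br)=C/[C@@H](C)CCC/C(C)=C/CC/C(C)=C/CCc1ccoc1 | intermediate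
20 | (5E)-5-[(2S,6E,10E)-13-(furan-3-yl)-2,6,10-trimethyltrideca-6,10-dien-1-ylidene]-4-hydroxy-3-methylfuran-2(5H)-one | OC1=C(C)C(=O)O/C1=C/[C@@H](C)CCC/C(C)=C/CC/C(C)=C/CCc1ccoc1 | intermediate
21 | octadecanoyl chloride (stearoyl chloride) | CCCCCCCCCCCCCCCCCC(=O)Cl | starting material
22 | (5E)-5-[(2S,6E,10E)-13-(furan-3-yl)-2,6,10-trimethyltrideca-6,10-dien-1-ylidene]-3-methyl-2-oxo-2,5-dihydrofuran-4-yl octadecanoate | CCCCCCCCCCCCCCCCCC(=O)OC1=C(C)C(=O)O/C1=C/[C@@H](C)CCC/C(C)=C/CC/C(C)=C/CCc1ccoc1 | target

Total step count: 13. Longest linear sequence: 11 steps (steps 1, 2, 3, 4, 6, 7, 8, 10, 11, 12, 13).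

Steps most likely to fail

Step 12. The vinyl bromide geometry may be lost by reversible conjugate addition before C–O coupling. The carboxylate may close 6-endo with loss of HBr to a pyranone. The keto acid may decarboxylate, or the bromide may be reduced off. The fallback sets out from 14 and comes back at 20, making the two ring bonds in separate steps and never exposing a beta-keto acid. Miyaura borylation with retention (B2pin2, PdCl2(dppf), KOPh, toluene, 50 °C) would give methyl (2Z,4S,8E,12E)-15-(furan-3-yl)-4,8,12-trimethyl-2-(4,4,5,5-tetramethyl-1,3,2-dioxaborolan-2-yl)pentadeca-2,8,12-trienoate F1. Oxidative Chan–Lam-type coupling with propanoic acid 16 (Cu(OAc)2, DMAP, 4 Å sieves, O2, MeCN, 40 °C) would then form O1–C5 with retention, giving the enol ester methyl (2E,4S,8E,12E)-15-(furan-3-yl)-4,8,12-trimethyl-2-(propanoyloxy)pentadeca-2,8,12-trienoate F2. Dieckmann cyclisation (LiN(SiMe3)2, THF, −78 °C) would close C3–C4 and give 20.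

Step 10. The E selectivity of the olefination may erode with this alpha-branched aliphatic aldehyde, and the base may epimerise the aldehyde before it reacts. The fallback sets out from 11 and comes back at 14, fixing the geometry by a syn hydrometalation instead. Corey–Fuchs olefination (CBr4, PPh3, Et3N, CH2Cl2, 0 °C) would give 3-[(3E,7E,12S)-14,14-dibromo-4,8,12-trimethyltetradeca-3,7,13-trien-1-yl]furan F3. Treatment with n-BuLi (2.1 equiv, THF, −78 °C) and then methyl chloroformate would give methyl (4S,8E,12E)-15-(furan-3-yl)-4,8,12-trimethylpentadeca-8,12-dien-2-ynoate F4. Syn hydrostannation with tin at C2 (Bu3SnH, Pd(PPh3)4, THF, 0 °C) would give methyl (2E,4S,8E,12E)-15-(furan-3-yl)-4,8,12-trimethyl-2-(tributylstannyl)pentadeca-2,8,12-trienoate F5. Bromodestannylation with retention (CuBr2, THF, 0 °C), which spares the furan and the alkenes, would give 14.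

Step 6. The Grignard reagent may attack the allylic system with transposition (gamma attack), homocouple, or react sluggishly with the acetate beside a magnesium carboxylate. The fallback sets out from 5 and comes back at 9 with the polarity reversed (allyl nucleophile, furylmethyl electrophile). Allylic substitution with sulfinate under zerovalent palladium (PhSO2Na, Pd(PPh3)4, THF/MeOH, rt) would give (2S,6E,10E)-2,6,10-trimethyl-12-(phenylsulfonyl)dodeca-6,10-dienoic acid F6. Its dianion (n-BuLi, 2.1 equiv, THF/HMPA, −78 °C) would be alkylated with 7 (NaI cat.) to (2S,6E,10E)-13-(furan-3-yl)-2,6,10-trimethyl-12-(phenylsulfonyl)trideca-6,10-dienoic acid F7, formed as a mixture of epimers at the sulfonyl carbon that converge in the next step. Reductive desulfonylation without alkene migration (PdCl2(dppp) cat., LiBHEt3, THF, 0 °C) would give 9.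

Further compounds
F1 | step 12 | methyl (2Z,4S,8E,12E)-15-(furan-3-yl)-4,8,12-trimethyl-2-(4,4,5,5-tetramethyl-1,3,2-dioxaborolan-2-yl)pentadeca-2,8,12-trienoate | COC(=O)C(\B1OC(C)(C)C(C)(C)O1)=C/[C@@H](C)CCC/C(C)=C/CC/C(C)=C/CCc1ccoc1
F2 | step 12 | methyl (2E,4S,8E,12E)-15-(furan-3-yl)-4,8,12-trimethyl-2-(propanoyloxy)pentadeca-2,8,12-trienoate | COC(=O)C(\OC(=O)CC)=C/[C@@H](C)CCC/C(C)=C/CC/C(C)=C/CCc1ccoc1
F3 | step 10 | 3-[(3E,7E,12S)-14,14-dibromo-4,8,12-trimethyltetradeca-3,7,13-trien-1-yl]furan | BrC(Br)=C[C@@H](C)CCC/C(C)=C/CC/C(C)=C/CCc1ccoc1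
F4 | step 10 | methyl (4S,8E,12E)-15-(furan-3-yl)-4,8,12-trimethylpentadeca-8,12-dien-2-ynoate | COC(=O)C#C[C@@H](C)CCC/C(C)=C/CC/C(C)=C/CCc1ccoc1
F5 | step 10 | methyl (2E,4S,8E,12E)-15-(furan-3-yl)-4,8,12-trimethyl-2-(tributylstannyl)pentadeca-2,8,12-trienoate | COC(=O)C(\[Sn](CCCC)(CCCC)CCCC)=C/[C@@H](C)CCC/C(C)=C/CC/C(C)=C/CCc1ccoc1
F6 | step 6 | (2S,6E,10E)-2,6,10-trimethyl-12-(phenylsulfonyl)dodeca-6,10-dienoic acid | OC(=O)[C@@H](C)CCC/C(C)=C/CC/C(C)=C/CS(=O)(=O)c1ccccc1
F7 | step 6 | (2S,6E,10E)-13-(furan-3-yl)-2,6,10-trimethyl-12-(phenylsulfonyl)trideca-6,10-dienoic acid | OC(=O)[C@@H](C)CCC/C(C)=C/CC/C(C)=C/C(Cc1ccoc1)S(=O)(=O)c1ccccc1
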